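**Plan**

1. The retrosynthesis opens, in one operation, O–C15 (dihydrofuran), C9O–C13 (oxolane) and C8–OH. C13 carries the oxolane oxygen, the vinyl ether carbon C14 and the CH2O carbon C16, which is the footprint of a 2‑ethynyl oxirane. The trans‑diaxial 8β‑OH/9α‑O pair beside the cis 7β‑acetate is the footprint of an 8α,9α‑epoxide opened by its neighbouring acetate.
2. Further cuts are C14–C15 (alkyne homologation), the C13–C16 oxirane (asymmetric epoxidation) and C12–C13 (alkyl–alkenyl cross‑coupling), leading back to (+)‑sclareolide, which supplies rings A and B with C5 and C10.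
3. Forward: sclareolide → 8‑ene ester → 8‑en‑7‑one → C12 iodide → 2‑substituted allylic alcohol → epoxy alcohol → alkynyl oxirane. Then the C6 oxygen (enolate hydroxylation), the 7β‑acetate and the 8α,9α‑epoxide are installed. The cascade closes the oxolane and, last, the dihydrofuran, and C6 is finally oxidised to the ketone.
4. Stereochemistry: C5 and C10 come from sclareolide; C13 from the Sharpless epoxidation, inverted once in the cascade; C9 from α‑face epoxidation; C8 from backside attack of the acetate; C7 from axial hydride delivery.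
5. Helpers: the 7‑acetate of the target doubles as neighbouring group (temporary dioxolanylium ring), and a triethylsilyl ether masks O6 until the end.

Key step: step 13

Remark: compounds 4, 5, 7 and 8 are drawn as the expected major 7β‑alcohols; C7 returns to the ketone in step 7, so this configuration has no bearing on the route. Compounds 1 and 6 and all named reagents are taken as commercial.

**Route**

Step 1
Reactants: 1 (+)-sclareolide
Product: 2 methyl 13,14,15,16-tetranorlabd-8-en-12-oate
Conditions: H2SO4 (conc.), MeOH, reflux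
Reagents that add atoms: methanol, CO
Why: Acid-catalysed lactone methanolysis with E1 loss of the tertiary C8–O bond should equilibrate under the strong acid to the tetrasubstituted 8(9)-alkene, leaving C5 and C10 untouched.

Step 2
Reactants: 2 methyl 13,14,15,16-tetranorlabd-8-en-12-oate
Product: 3 methyl 7-oxo-13,14,15,16-tetranorlabd-8-en-12-oate
Conditions: Na2CrO4, NaOAc, AcOH/Ac2O, 40 °C
Reagents that add atoms: sodium chromate, [Na+].[Na+].[O-][Cr](=O)(=O)[O-]
Why: Chromate allylic oxidation of a drim-8-ene should attack the ring methylene C7, whose axial C–H bond is aligned with the alkene, rather than the side-chain methylene C11 or the C17 methyl group, giving the 8-en-7-one.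

Step 3
Reactants: 3 methyl 7-oxo-13,14,15,16-tetranorlabd-8-en-12-oate
Product: 4 13,14,15,16-tetranorlabd-8-ene-7β,12-diol
Conditions: i-Bu2AlH (excess), CH2Cl2, −78 to 0 °C
Reagents that add atoms: none
Why: Aluminium hydride reduction of the ester to the primary alcohol and 1,2-reduction of the hindered enone, with hydride delivered axially from the α face opposite to the C10 methyl group, should give mainly the 7β-alcohol.

Step 4
Reactants: 4 13,14,15,16-tetranorlabd-8-ene-7β,12-diol
Product: 5 12-iodo-13,14,15,16-tetranorlabd-8-en-7β-ol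
Conditions: PPh3, I2, imidazole (1.05 equiv each), CH2Cl2, −20 to 0 °C
Reagents that add atoms: iodine, II
Why: Appel iodination should activate the unhindered primary C12 alcohol much faster than the secondary C7 alcohol flanked by the tetrasubstituted alkene, so one equivalent of reagent at low temperature gives the primary iodide.

Step 5
Reactants: 5 12-iodo-13,14,15,16-tetranorlabd-8-en-7β-ol, 6 2-bromoprop-2-en-1-ol
Product: 7 15-norlabda-8,13(16)-diene-7β,14-diol
Conditions: NiI2 (10 mol %), 4,4′-di-tert-butyl-2,2′-bipyridine, Mn powder, NaI (cat.), DMA, 25 °C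
Reagents that add atoms: none
Why: Nickel-catalysed reductive cross-electrophile coupling of a primary alkyl iodide with a 1,1-disubstituted alkenyl bromide (alkyl radical captured by the alkenylnickel species, manganese as terminal reductant) tolerates free hydroxyl groups and forms C12–C13 without creating a stereocenter.

Step 6
Reactants: 7 15-norlabda-8,13(16)-diene-7β,14-diol
Product: 8 (13R)-13,16-epoxy-15-norlabd-8-ene-7β,14-diol
Conditions: Ti(OiPr)4 (10 mol %), D-(−)-diethyl tartrate, t-BuOOH, 4 Å molecular sieves, CH2Cl2, −20 °C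
Reagents that add atoms: tert-butyl hydroperoxide, CC(C)(C)OO
Why: Sharpless asymmetric epoxidation of the primary 2-substituted allylic alcohol with the D-(−)-tartrate sets the (13R)-oxirane under reagent control, while the cyclic secondary allylic alcohol with its tetrasubstituted alkene is a very slow substrate for the titanium tartrate catalyst and should stay untouched.

Step 7
Reactants: 8 (13R)-13,16-epoxy-15-norlabd-8-ene-7β,14-diol
Product: 9 (13S)-13,16-epoxy-7-oxo-15-norlabd-8-en-14-al
Conditions: Dess–Martin periodinane (3 equiv), pyridine, CH2Cl2, 0 to 23 °C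
Reagents that add atoms: none
Why: Dess–Martin oxidation of both hydroxyl groups returns the ring allylic alcohol to the 8-en-7-one and turns the primary alcohol into an α-quaternary epoxy aldehyde that cannot epimerise (the descriptor at C13 changes only because the priorities change).

Step 8
Reactants: 9 (13S)-13,16-epoxy-7-oxo-15-norlabd-8-en-14-al
Product: 10 (13R)-13,16-epoxylabd-8-en-14-yn-7-one
Conditions: dimethyl (1-diazo-2-oxopropyl)phosphonate, K2CO3, MeOH, 0 to 23 °C
Reagents that add atoms: dimethyl (1-diazo-2-oxopropyl)phosphonate, CC(=O)C(=[N+]=[N-])P(=O)(OC)OC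
Why: Ohira–Bestmann (Seyferth–Gilbert) homologation converts the aldehyde into the terminal alkyne through an alkylidene carbene 1,2-hydrogen shift, the quaternary oxirane carbon keeps its configuration, and the hindered enone is inert to K2CO3 in methanol.

Step 9
Reactants: 10 (13R)-13,16-epoxylabd-8-en-14-yn-7-one
Product: 12 (13R)-13,16-epoxy-6α-(triethylsilyloxy)labd-8-en-14-yn-7-one, via hydroxy enone 11 (not isolated)
Conditions: KN(SiMe3)2, THF, −78 °C; 2-(phenylsulfonyl)-3-phenyloxaziridine; then Et3SiCl, −78 to 0 °C
Reagents that add atoms: 2-(phenylsulfonyl)-3-phenyloxaziridine, O=S(=O)(c1ccccc1)N1OC1c1ccccc1; chlorotriethylsilane, CC[Si](Cl)(CC)CC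
Why: Kinetic α′-deprotonation of the enone at C6 (the ketone is several pKa units more acidic than the alkyne C–H), Davis oxaziridine hydroxylation of the cross-conjugated enolate from the α face opposite to the axial C10 and C4β methyl groups, and silylation of the potassium alkoxide in the same flask install the protected C6 oxygen, whose configuration is lost again when C6 becomes the ketone in step 15.

Step 10
Reactants: 12 (13R)-13,16-epoxy-6α-(triethylsilyloxy)labd-8-en-14-yn-7-one
Product: 13 (13R)-13,16-epoxy-6α-(triethylsilyloxy)labd-8-en-14-yn-7β-ol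
Conditions: NaBH4, CeCl3·7H2O, MeOH/THF, −78 °C
Reagents that add atoms: none
Why: Luche 1,2-reduction with axial hydride delivery from the α face, opposite to the C10 methyl group, should give the pseudo-equatorial 7β-alcohol that carries the acetate of the target.

Step 11
Reactants: 13 (13R)-13,16-epoxy-6α-(triethylsilyloxy)labd-8-en-14-yn-7β-ol
Product: 14 (13R)-7β-acetoxy-13,16-epoxy-6α-(triethylsilyloxy)labd-8-en-14-yne
Conditions: Ac2O, pyridine, DMAP (cat.), CH2Cl2, 0 to 23 °C
Reagents that add atoms: acetic anhydride, CC(=O)OC(C)=O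
Why: DMAP-catalysed acetylation of the only free hydroxyl group installs the acetate that later serves as neighbouring group.

Step 12
Reactants: 14 (13R)-7β-acetoxy-13,16-epoxy-6α-(triethylsilyloxy)labd-8-en-14-yne
Product: 15 (13R)-7β-acetoxy-8α,9α:13,16-diepoxy-6α-(triethylsilyloxy)labd-14-yne
Conditions: mCPBA, NaHCO3 (buffer), CH2Cl2, 0 °C
Reagents that add atoms: 3-chloroperoxybenzoic acid, OOC(=O)c1cccc(Cl)c1
Why: Prilezhaev epoxidation of the electron-rich tetrasubstituted alkene from the α face, opposite to the axial C10 methyl group and the 7β-acetate, sets the α-oxygen at C9 (and at C8, to be inverted in step 13), while the terminal alkyne and the oxirane are inert to the buffered peracid.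

Step 13
Reactants: 15 (13R)-7β-acetoxy-8α,9α:13,16-diepoxy-6α-(triethylsilyloxy)labd-14-yne
Product: 17 (13S)-7β-acetoxy-9α,13:15,16-diepoxy-6α-(triethylsilyloxy)labd-14-en-8β-ol, via cyclic hemiorthoacetate 16 (not isolated)
Conditions: (Ph3P)AuNTf2 (5 mol %), H2O (3 equiv), CH2Cl2, −20 to 0 °C; then Et3N
Reagents that add atoms: water, O
Why: Proposed new method: the cationic monovalent gold complex binds the terminal alkyne and polarises the adjacent oxirane, so that the oxygen of the 8α,9α-epoxide opens it at the tertiary propargylic carbon C13 with inversion (5-exo-tet, oxolane ring), and the bicyclic epoxonium ion so formed is opened at C8 from the β face by the carbonyl oxygen of the 7β-acetate to give a cis-fused 1,3-dioxolan-2-ylium ion. The liberated C16 alkoxide adds anti to the gold-bound alkyne at C15 (5-endo-dig, dihydrofuran ring, the last ring of the skeleton to close), water adds to the dioxolanylium carbon to give hemiorthoacetate 16, the proton set free protodeaurates the vinylgold, and 16 collapses to the hydroxy acetate, the less hindered secondary 7-acetate being reached by acyl equilibration on the Et3N quench. The closest known reaction types are the gold-catalysed alkoxylative cyclisation of 2-alkynyl oxiranes with alcohols to 3-alkoxy-2,3-dihydrofurans and acid-triggered 1,5-diepoxide relay cascades terminated by an ester or carbonate carbonyl, which have not been combined on a substrate of this kind. C13 (S) follows from inversion of the Sharpless-derived (13R)-oxirane, C8 from backside acetoxonium formation on the α-epoxide (8β-oxygen, 8α-methyl), and C9 keeps its α-oxygen because that C–O bond is never broken. The step needs 5-exo attack at C13 rather than 6-endo attack at C16 (secured by the tertiary propargylic terminus), the C9 oxygen alone as ring oxygen (O8 stays masked in the dioxolanylium ion until the oxolane exists, which excludes a 6-exo closure through O8), and arrest before ionisation at C13 aromatises the product to the furan (low temperature, no added Brønsted acid, amine quench).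

Step 14
Reactants: 17 (13S)-7β-acetoxy-9α,13:15,16-diepoxy-6α-(triethylsilyloxy)labd-14-en-8β-ol
Product: 18 (13S)-7β-acetoxy-9α,13:15,16-diepoxylabd-14-ene-6α,8β-diol
Conditions: Bu4NF, AcOH (1:1), THF, 0 °C
Reagents that add atoms: none
Why: Fluoride cleavage of the triethylsilyl ether under acetic acid buffering should keep the C6 alkoxide from attacking the neighbouring acetate and is mild enough for the spiro enol ether.

Step 15
Reactants: 18 (13S)-7β-acetoxy-9α,13:15,16-diepoxylabd-14-ene-6α,8β-diol
Product: 19 (13S)-7β-acetoxy-9α,13:15,16-diepoxy-8β-hydroxylabd-14-en-6-one (CNP0284584.1)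
Conditions: Dess–Martin periodinane, pyridine, CH2Cl2, 0 °C
Reagents that add atoms: none
Why: Dess–Martin oxidation of the secondary C6 alcohol under pyridine buffering leaves the tertiary alcohol, the acetate and the acid-labile spiro enol ether untouched, and C5 and C7 remain in their thermodynamically preferred configurations (trans ring fusion, equatorial acetate).

**Compound list**

1 | (+)-sclareolide | C1C[C@H]2C(C)(C)CCC[C@]2(C)[C@H]3CC(=O)O[C@]13C | starting material
2 | methyl 13,14,15,16-tetranorlabd-8-en-12-oate | C1C[C@H]2C(C)(C)CCC[C@]2(C)C(CC(=O)OC)=C1C | intermediate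
3 | methyl 7-oxo-13,14,15,16-tetranorlabd-8-en-12-oate | O=C1C[C@H]2C(C)(C)CCC[C@]2(C)C(CC(=O)OC)=C1C | intermediate
4 | 13,14,15,16-tetranorlabd-8-ene-7β,12-diol | O[C@H]1C[C@H]2C(C)(C)CCC[C@]2(C)C(CCO)=C1C | intermediate
5 | 12-iodo-13,14,15,16-tetranorlabd-8-en-7β-ol | O[C@H]1C[C@H]2C(C)(C)CCC[C@]2(C)C(CCI)=C1C | intermediate
6 | 2-bromoprop-2-en-1-ol | OCC(Br)=C | starting material
7 | 15-norlabda-8,13(16)-diene-7β,14-diol | O[C@H]1C[C@H]2C(C)(C)CCC[C@]2(C)C(CCC(=C)CO)=C1C | intermediate
8 | (13R)-13,16-epoxy-15-norlabd-8-ene-7β,14-diol | O[C@H]1C[C@H]2C(C)(C)CCC[C@]2(C)C(CC[C@@]3(CO)CO3)=C1C | intermediate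
9 | (13S)-13,16-epoxy-7-oxo-15-norlabd-8-en-14-al | O=C1C[C@H]2C(C)(C)CCC[C@]2(C)C(CC[C@@]3(C=O)CO3)=C1C | intermediate
10 | (13R)-13,16-epoxylabd-8-en-14-yn-7-one | O=C1C[C@H]2C(C)(C)CCC[C@]2(C)C(CC[C@@]3(C#C)CO3)=C1C | intermediate
11 | (13R)-13,16-epoxy-6α-hydroxylabd-8-en-14-yn-7-one (hydroxy enone, as its potassium alkoxide in the flask) | O=C1[C@H](O)[C@H]2C(C)(C)CCC[C@]2(C)C(CC[C@@]3(C#C)CO3)=C1C | intermediate
12 | (13R)-13,16-epoxy-6α-(triethylsilyloxy)labd-8-en-14-yn-7-one | O=C1[C@H](O[Si](CC)(CC)CC)[C@H]2C(C)(C)CCC[C@]2(C)C(CC[C@@]3(C#C)CO3)=C1C | intermediate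
13 | (13R)-13,16-epoxy-6α-(triethylsilyloxy)labd-8-en-14-yn-7β-ol | O[C@H]1[C@H](O[Si](CC)(CC)CC)[C@H]2C(C)(C)CCC[C@]2(C)C(CC[C@@]3(C#C)CO3)=C1C | intermediate
14 | (13R)-7β-acetoxy-13,16-epoxy-6α-(triethylsilyloxy)labd-8-en-14-yne | CC(=O)O[C@H]1[C@H](O[Si](CC)(CC)CC)[C@H]2C(C)(C)CCC[C@]2(C)C(CC[C@@]3(C#C)CO3)=C1C | intermediate
15 | (13R)-7β-acetoxy-8α,9α:13,16-diepoxy-6α-(triethylsilyloxy)labd-14-yne | CC(=O)O[C@H]1[C@H](O[Si](CC)(CC)CC)[C@H]2C(C)(C)CCC[C@]2(C)[C@]4(CC[C@@]3(C#C)CO3)O[C@]14C | intermediate
16 | cyclic hemiorthoacetate: (13S)-9α,13:15,16-diepoxy-7β,8β-(1-hydroxyethylidenedioxy)-6α-(triethylsilyloxy)labd-14-ene (either configuration at the orthoester carbon) | CC1(O)O[C@H]2[C@H](O[Si](CC)(CC)CC)[C@H]3C(C)(C)CCC[C@]3(C)[C@@]3(CC[C@@]4(C=COC4)O3)[C@@]2(C)O1 | intermediate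
17 | (13S)-7β-acetoxy-9α,13:15,16-diepoxy-6α-(triethylsilyloxy)labd-14-en-8β-ol | CC(=O)O[C@H]1[C@H](O[Si](CC)(CC)CC)[C@H]2C(C)(C)CCC[C@]2(C)[C@@]2(CC[C@@]3(C=COC3)O2)[C@@]1(C)O | intermediate
18 | (13S)-7β-acetoxy-9α,13:15,16-diepoxylabd-14-ene-6α,8β-diol | CC(=O)O[C@H]1[C@H](O)[C@H]2C(C)(C)CCC[C@]2(C)[C@@]2(CC[C@@]3(C=COC3)O2)[C@@]1(C)O | intermediate
19 | (13S)-7β-acetoxy-9α,13:15,16-diepoxy-8β-hydroxylabd-14-en-6-one (CNP0284584.1) | CC(=O)O[C@H]1C(=O)[C@H]2C(C)(C)CCC[C@]2(C)[C@@]2(CC[C@@]3(C=COC3)O2)[C@@]1(C)O | target

**Step count and risks**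

Total steps: 15. Longest linear sequence: 15 steps (from 1).

Steps most likely to fail:

1. Step 13 (proposed new method). The π-acid alone may fail to start the epoxide relay. Premature hydrolysis of the dioxolanylium ion would free the C8 hydroxyl, which could then close a six-membered ether onto C13. Ionisation of the product at C13 would aromatise the dihydrofuran to the 3-substituted furan with loss of the C9–O–C13 bond. The fallback uses known chemistry in two operations and sets out from 15. Catalytic camphorsulfonic acid in CH2Cl2/H2O at 0 °C (acyloxy-assisted trans-diaxial opening of the ring epoxide, then acid-catalysed 5-exo opening of the tertiary oxirane by the C9 hydroxyl) should give the acid-stable alkynol (13S)-7β-acetoxy-9α,13-epoxy-6α-(triethylsilyloxy)labd-14-yne-8β,16-diol F1. Molybdenum-vinylidene endo-cycloisomerisation of this homopropargylic alcohol (Mo(CO)6, Et3N, Et2O, hν) then closes the dihydrofuran under basic conditions and comes back to the route at 17.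

2. Step 9. Deprotonation at the hindered C6–H may be slow, so that γ-deprotonation at C11 or C17 and oxidation of the extended dienolate take over; the alkoxide may also add to the sulfonimine instead of being silylated. The fallback sets out from 10 and replaces the kinetic enolate by a manganese enolate/α′-keto radical pathway. Trivalent manganese α′-acetoxylation (Mn(OAc)3·2H2O, benzene, reflux) gives (13R)-6α-acetoxy-13,16-epoxylabd-8-en-14-yn-7-one F2. Methanolysis (K2CO3, MeOH, 0 °C) gives 11, and a separate silylation (Et3SiCl, imidazole, DMF) comes back at 12.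

3. Step 5. Hydrodehalogenation or homodimerisation of the two halides may outrun the cross-coupling, and the unprotected bromoallylic alcohol may bind nickel and stall the cycle. The fallback sets out from 5 and builds the 2-substituted allylic alcohol by carbonyl chemistry. Alkylation of sodium triethyl phosphonoacetate (NaH, THF/DMF) gives ethyl 13-(diethoxyphosphoryl)-7β-hydroxy-15,16-dinorlabd-8-en-14-oate F3 (both C13 epimers). Horner–Wadsworth–Emmons methylenation with aqueous formaldehyde and K2CO3 gives ethyl 7β-hydroxy-15-norlabda-8,13(16)-dien-14-oate F4. Reduction with i-Bu2AlH comes back at 7.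

**Further compounds**

F1 | step 13 | (13S)-7β-acetoxy-9α,13-epoxy-6α-(triethylsilyloxy)labd-14-yne-8β,16-diol | CC(=O)O[C@H]1[C@H](O[Si](CC)(CC)CC)[C@H]2C(C)(C)CCC[C@]2(C)[C@@]2(CC[C@](C#C)(CO)O2)[C@@]1(C)O
F2 | step 9 | (13R)-6α-acetoxy-13,16-epoxylabd-8-en-14-yn-7-one | O=C1[C@H](OC(C)=O)[C@H]2C(C)(C)CCC[C@]2(C)C(CC[C@@]3(C#C)CO3)=C1C
F3 | step 5 | ethyl 13-(diethoxyphosphoryl)-7β-hydroxy-15,16-dinorlabd-8-en-14-oate | O[C@H]1C[C@H]2C(C)(C)CCC[C@]2(C)C(CCC(C(=O)OCC)P(=O)(OCC)OCC)=C1C
F4 | step 5 | ethyl 7β-hydroxy-15-norlabda-8,13(16)-dien-14-oate | O[C@H]1C[C@H]2C(C)(C)CCC[C@]2(C)C(CCC(=C)C(=O)OCC)=C1C
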